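In the target, the carboxyl carbon, arene carbons C1 and C6 (bearing carboxyl and side chain), the benzylic methylene C1' and the ketone carbon C2' form an unbroken five-carbon sequence with a carbonyl carbon at each end; bonding those ends gives the five-membered ring of a 1-indanone fused to the benzene ring. The key step exploits this: intramolecular Friedel–Crafts acylation of racemic 13-(benzyloxy)-2-(3,5-dimethoxybenzyl)tridecanoic acid forms the C1–carboxyl carbon bond and closes that ring in one operation, at the only site the symmetric dimethoxyarene offers. Enolate hydroxylation and periodate scission reopen the ring; BCl3 then frees the C2 phenol and the terminal alcohol.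

Key step: step 3

Assumption: the target is achiral and is treated as the open-chain keto acid; the single stereocentre of 6, 7, 8 and 10 disappears in step 5, so these are carried as racemates, and 3-(3,5-dimethoxyphenyl)propanoic acid is taken as a purchasable starting material.

Step 1
Reactants: 1 11-bromoundecan-1-ol; 2 benzyl 2,2,2-trichloroacetimidate
Product: 3 benzyl 11-bromoundecyl ether
Conditions: TfOH (cat.), CH2Cl2/cyclohexane, 0 °C to rt
Reagents that add atoms: benzyl 2,2,2-trichloroacetimidate (compound 2), ClC(Cl)(Cl)C(=N)OCc1ccccc1
Why: Acid-catalysed O-benzylation by a trichloroacetimidate: the protonated imidate hands its benzyl group to the primary alcohol and leaves as neutral trichloroacetamide, and because no alkoxide is ever formed the primary bromide is neither displaced nor eliminated.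

Step 2
Reactants: 4 3-(3,5-dimethoxyphenyl)propanoic acid; 3 benzyl 11-bromoundecyl ether
Product: 6 rac-13-(benzyloxy)-2-(3,5-dimethoxybenzyl)tridecanoic acid, via dilithium enediolate 5 (not isolated)
Conditions: LiN(iPr)2 (commercial solution, 2.1 equiv per acid), THF, −78 to 0 °C; then 3, DMPU, 0 °C to rt; 1 M HCl work-up
Reagents that add atoms: none
Why: Alkylation of a carboxylic acid dianion: two equivalents of LiN(iPr)2 convert 4 into its lithium enediolate 5, whose alpha carbon displaces bromide from the unhindered primary halide 3 by SN2 substitution (DMPU loosens the aggregates), and the one new stereocentre is set without control, so 6 forms as the racemate, which suffices because this carbon ends as the achiral ketone carbon C2'.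

Step 3
Reactants: 6 rac-13-(benzyloxy)-2-(3,5-dimethoxybenzyl)tridecanoic acid
Product: 8 rac-2-[11-(benzyloxy)undecyl]-5,7-dimethoxyindan-1-one, via acid chloride 7 (not isolated)
Conditions: (COCl)2, DMF (cat.), CH2Cl2, 0 °C to rt, evaporate; then SnCl4 (2 equiv), CH2Cl2, −78 to −20 °C; cold 1 M HCl quench
Reagents that add atoms: none
Why: Oxalyl chloride with catalytic DMF turns the acid into acid chloride 7, which SnCl4 ionises to an acylium ion; the ring carbon ortho to the benzylic tether attacks it and proton loss restores aromaticity, forming the bond from arene C1 (target numbering) to the future carboxyl carbon. This is an intramolecular Friedel–Crafts acylation, the standard conversion of 3-arylpropanoyl chlorides into 1-indanones. The single ring closes as a five-membered carbocycle by annulative electrophilic aromatic substitution, the attacking arene C=C bond lying inside the new ring and the acylium C–O bond outside it. No stereocentre is created; the existing alpha carbon stays racemic, which is immaterial because it becomes the ketone carbon C2' in step 5. The selectivity required is regiochemical and the substrate supplies it: the two positions ortho to the tether are equivalent by symmetry and each is ortho to one methoxy group and para to the other, whereas the position between the methoxy groups is para to the tether and beyond the reach of a three-atom chain. The ketone product is deactivated towards a second acylation, and the simple primary benzyl ether, which offers SnCl4 no chelate, should persist below 0 °C.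

Step 4
Reactants: 8 rac-2-[11-(benzyloxy)undecyl]-5,7-dimethoxyindan-1-one
Product: 10 rac-2-[11-(benzyloxy)undecyl]-2-hydroxy-5,7-dimethoxyindan-1-one, via potassium enolate 9 (not isolated)
Conditions: KN(SiMe3)2, THF, −78 °C; then 2-(phenylsulfonyl)-3-phenyloxaziridine, −78 °C; aq. NH4Cl
Reagents that add atoms: 2-(phenylsulfonyl)-3-phenyloxaziridine, O=S(=O)(c1ccccc1)N1OC1c1ccccc1
Why: Davis oxidation, the hydroxylation of an enolate by an N-sulfonyloxaziridine: C2 is the only enolisable carbon of 8, since the other neighbour of the carbonyl group is arene carbon C7a, so KN(SiMe3)2 gives a single enolate that attacks the oxaziridine oxygen, and the new tertiary carbinol centre forms without facial control as a racemate, which is harmless because step 5 destroys it.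

Step 5
Reactants: 10 rac-2-[11-(benzyloxy)undecyl]-2-hydroxy-5,7-dimethoxyindan-1-one
Product: 11 2-[13-(benzyloxy)-2-oxotridecyl]-4,6-dimethoxybenzoic acid
Conditions: NaIO4, THF/H2O, rt
Reagents that add atoms: water, O
Why: Periodate cleavage of an alpha-ketol (glycol-type scission through the ketone hydrate, which brings in the new carboxyl oxygen, and a cyclic periodate ester): only the C1–C2 bond carries oxygen on both carbons, so the indanone carbonyl becomes the aryl carboxyl group and the carbinol carbon becomes the C2' ketone, while the ethers and the arene are inert to NaIO4.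

Step 6
Reactants: 11 2-[13-(benzyloxy)-2-oxotridecyl]-4,6-dimethoxybenzoic acid
Product: 12 2-hydroxy-6-(13-hydroxy-2-oxotridecyl)-4-methoxybenzoic acid (target)
Conditions: BCl3 (6 equiv), C6HMe5 (3 equiv), CH2Cl2, −78 to 0 °C; then H2O, THF, 0 °C
Reagents that add atoms: none
Why: Lewis acid ether cleavage: BCl3 bound between the carboxyl group and the ortho methoxy oxygen at C2 delivers chloride to that methyl group alone (chelation-controlled demethylation that leaves the C4 methoxy group), and the same reagent dealkylates the primary benzyl ether, whose benzyl cation is trapped by pentamethylbenzene before it can alkylate the electron-rich ring.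

Compound list
1 | 11-bromoundecan-1-ol | OCCCCCCCCCCCBr | starting material
2 | benzyl 2,2,2-trichloroacetimidate | ClC(Cl)(Cl)C(=N)OCc1ccccc1 | starting material
3 | benzyl 11-bromoundecyl ether | BrCCCCCCCCCCCOCc1ccccc1 | intermediate
4 | 3-(3,5-dimethoxyphenyl)propanoic acid | COc1cc(CCC(=O)O)cc(OC)c1 | starting material
5 | dilithium 3-(3,5-dimethoxyphenyl)prop-1-ene-1,1-diolate (enediolate of 4, not isolated) | COc1cc(CC=C([O-])[O-])cc(OC)c1.[Li+].[Li+] | intermediate
6 | rac-13-(benzyloxy)-2-(3,5-dimethoxybenzyl)tridecanoic acid | COc1cc(CC(CCCCCCCCCCCOCc2ccccc2)C(=O)O)cc(OC)c1 | intermediate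
7 | rac-13-(benzyloxy)-2-(3,5-dimethoxybenzyl)tridecanoyl chloride (not isolated) | COc1cc(CC(CCCCCCCCCCCOCc2ccccc2)C(Cl)=O)cc(OC)c1 | intermediate
8 | rac-2-[11-(benzyloxy)undecyl]-5,7-dimethoxyindan-1-one | COc1cc(OC)c2C(=O)C(CCCCCCCCCCCOCc3ccccc3)Cc2c1 | intermediate
9 | potassium 2-[11-(benzyloxy)undecyl]-4,6-dimethoxy-1H-inden-3-olate (enolate of 8, not isolated) | COc1cc(OC)c2C([O-])=C(CCCCCCCCCCCOCc3ccccc3)Cc2c1.[K+] | intermediate
10 | rac-2-[11-(benzyloxy)undecyl]-2-hydroxy-5,7-dimethoxyindan-1-one | COc1cc(OC)c2C(=O)C(O)(CCCCCCCCCCCOCc3ccccc3)Cc2c1 | intermediate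
11 | 2-[13-(benzyloxy)-2-oxotridecyl]-4,6-dimethoxybenzoic acid | COc1cc(OC)c(C(=O)O)c(CC(=O)CCCCCCCCCCCOCc2ccccc2)c1 | intermediate
12 | 2-hydroxy-6-(13-hydroxy-2-oxotridecyl)-4-methoxybenzoic acid (no stereocentre) | COc1cc(O)c(C(=O)O)c(CC(=O)CCCCCCCCCCCO)c1 | target

Total step count: 6. Longest linear sequence: 6 steps (1 → 3 → 6 → 8 → 10 → 11 → 12).

Steps most likely to fail

Step 3. The benzyl ether may be cleaved or O-acylated by the acylium ion and SnCl4, intermolecular acylation may compete, or the methoxy group next to the new carbonyl may be demethylated. The fallback closes the ring before the chain is present. It sets out from 4: cyclodehydration with P2O5 in MeSO3H at rt should give 5,7-dimethoxyindan-1-one F1. C-Methoxycarbonylation (NaH, dimethyl carbonate, THF, reflux) should give methyl 5,7-dimethoxy-1-oxoindane-2-carboxylate F2. Alkylation of its stabilised enolate with bromide 3 (K2CO3, KI cat., DMF, 60 °C) should give methyl 2-[11-(benzyloxy)undecyl]-5,7-dimethoxy-1-oxoindane-2-carboxylate F3. Krapcho dealkoxycarbonylation (LiCl, H2O, DMSO, 150 °C) comes back to the route at 8.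

Step 6. The liberated 2-(2-oxoalkyl)benzoic acid may undergo enol lactonisation under BCl3 and HCl, or one of the two ethers may be cleaved incompletely. The fallback makes the lactone on purpose and opens it under base at the end. It sets out from 11: acid-catalysed cyclodehydration (TsOH cat., toluene, reflux with removal of water) should give 3-[11-(benzyloxy)undecyl]-6,8-dimethoxy-1H-isochromen-1-one F6. BCl3 with C6HMe5 (CH2Cl2, −78 to 0 °C) should remove the methyl of the methoxy group beside the lactone carbonyl and the benzyl group, giving 8-hydroxy-3-(11-hydroxyundecyl)-6-methoxy-1H-isochromen-1-one F7. Aqueous KOH in EtOH then opens the enol lactone, and acidification to pH 3 at 0 °C comes back to the route at 12.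

Step 5. Ketol scission may be slow or incomplete because the electron-rich, ortho-substituted aryl ketone resists the hydration that periodate needs. The fallback cleaves a true glycol instead. It sets out from 10: NaBH4 (MeOH, 0 °C) should give 2-[11-(benzyloxy)undecyl]-5,7-dimethoxyindane-1,2-diol F4 (racemic diastereomer mixture). Pb(OAc)4 (CH2Cl2, 0 °C), which cleaves cis and trans diols alike, should give 2-[13-(benzyloxy)-2-oxotridecyl]-4,6-dimethoxybenzaldehyde F5, used at once to forestall intramolecular aldol condensation. Pinnick oxidation (NaClO2, NaH2PO4, 2-methyl-2-butene, tBuOH/H2O) comes back to the route at 11.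

Further compounds
F1 | step 3 | 5,7-dimethoxyindan-1-one | COc1cc(OC)c2C(=O)CCc2c1
F2 | step 3 | rac-methyl 5,7-dimethoxy-1-oxoindane-2-carboxylate | COC(=O)C1Cc2cc(OC)cc(OC)c2C1=O
F3 | step 3 | rac-methyl 2-[11-(benzyloxy)undecyl]-5,7-dimethoxy-1-oxoindane-2-carboxylate | COC(=O)C1(CCCCCCCCCCCOCc3ccccc3)Cc2cc(OC)cc(OC)c2C1=O
F4 | step 5 | 2-[11-(benzyloxy)undecyl]-5,7-dimethoxyindane-1,2-diol (racemic, diastereomer mixture) | COc1cc(OC)c2C(O)C(O)(CCCCCCCCCCCOCc3ccccc3)Cc2c1
F5 | step 5 | 2-[13-(benzyloxy)-2-oxotridecyl]-4,6-dimethoxybenzaldehyde | COc1cc(OC)c(C=O)c(CC(=O)CCCCCCCCCCCOCc2ccccc2)c1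
F6 | step 6 | 3-[11-(benzyloxy)undecyl]-6,8-dimethoxy-1H-isochromen-1-one | COc1cc(OC)c2c(c1)C=C(CCCCCCCCCCCOCc3ccccc3)OC2=O
F7 | step 6 | 8-hydroxy-3-(11-hydroxyundecyl)-6-methoxy-1H-isochromen-1-one | COc1cc(O)c2c(c1)C=C(CCCCCCCCCCCO)OC2=O
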